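**Plan**

1. Target: (3S,5R)-1-(4-hydroxy-3-methoxyphenyl)tetradecane-3,5-diol (chain numbered from the benzylic CH2 as C1), a 1,3-syn diol on an unbranched C14 chain; its only ring, the guaiacol benzene ring, is bought and stays a spectator.
2. Retrosynthesis: remove the benzyl group; take the C3 carbinol back to a C3 ketone (1,3-syn reduction directed by O5); take the ketone back to a 1,3-dithiane; then cut both bonds at C3 in one operation, C3–C4 (dithiane carbanion plus the terminal CH2 of (R)-2-nonyloxirane) and C2–C3 (alkylation by a 2-arylethyl iodide).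
3. Enabling feature: C3 is an oxygen-bearing carbon flanked by two CH2 groups (C2 and C4) with O5 in the 1,3-position, so C3 can serve as a silyl-dithiane linchpin carbanion. The atoms Si–C3–C4–C5–O5 are placed for a 1,4 silyl shift that hands the negative charge back to C3; the temporary six-membered 1,3-dithiane ring (S–C3–S) holds C3 at the ketone level until step 7.
4. Forward: epoxide 4 (steps 1–2) and iodide 7 (steps 3–4) are joined with silyl dithiane 8 in one flask (step 5, whole C14 chain); then desilylation, dithiane hydrolysis, syn reduction and hydrogenolysis follow. No ring is formed in the route.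
5. Stereochemistry: C5 (R) comes from (R)-epichlorohydrin and its C–O bond is never broken; C3 (S) is set in step 8 by boron-chelate-controlled hydride addition relayed from C5.
6. Remark: the phenol is carried as its benzyl ether from step 3 to step 9; compounds 1, 2, 5 and 8 are taken as commercial.

Key step: step 5

**Route**

Step 1
Reactants: 1 (R)-epichlorohydrin; 2 octylmagnesium bromide
Product: 3 (2R)-1-chloroundecan-2-ol
Conditions: CuI (10 mol %), THF, −40 → 0 °C; then cold 1 M HCl
Reagents that add atoms: none
Why: Copper-catalysed Grignard opening of a terminal epoxide proceeds by SN2 attack at the unsubstituted ring CH2, so the octyl group should be added without touching the stereocentre or the C–Cl bond, giving the (R) carbinol.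

Step 2
Reactants: 3 (2R)-1-chloroundecan-2-ol
Product: 4 (2R)-2-nonyloxirane
Conditions: NaOH (powdered), Et2O, rt
Reagents that add atoms: none
Why: Intramolecular Williamson etherification of the chlorohydrin alkoxide displaces the primary chloride and closes the oxirane without breaking the C–O bond at the stereocentre, so the (R) configuration should be kept.

Step 3
Reactants: 5 4-(2-hydroxyethyl)-2-methoxyphenol (homovanillyl alcohol)
Product: 6 2-[4-(benzyloxy)-3-methoxyphenyl]ethan-1-ol
Conditions: BnBr, K2CO3, acetone, reflux
Reagents that add atoms: benzyl bromide, BrCc1ccccc1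
Why: In this Williamson ether synthesis K2CO3 deprotonates only the phenol and not the aliphatic alcohol, so benzylation should take place at the phenolic oxygen alone.

Step 4
Reactants: 6 2-[4-(benzyloxy)-3-methoxyphenyl]ethan-1-ol
Product: 7 1-(benzyloxy)-4-(2-iodoethyl)-2-methoxybenzene
Conditions: I2, PPh3, imidazole, CH2Cl2, 0 °C → rt
Reagents that add atoms: iodine, II
Why: In this Appel-type iodination the primary alcohol is activated as an alkoxyphosphonium ion and displaced by iodide in an SN2 step, under conditions that leave both aryl ethers untouched.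

Step 5
Reactants: 8 2-(tert-butyldimethylsilyl)-1,3-dithiane; 4 (2R)-2-nonyloxirane; 7 1-(benzyloxy)-4-(2-iodoethyl)-2-methoxybenzene
Product: 12 tert-butyl{[(2R)-1-(2-{2-[4-(benzyloxy)-3-methoxyphenyl]ethyl}-1,3-dithian-2-yl)undecan-2-yl]oxy}dimethylsilane, via lithiated silyl dithiane 9 (not isolated), via lithium alkoxide 10 (not isolated), via relayed dithianyllithium 11 (not isolated)
Conditions: t-BuLi, Et2O, −78 → −45 °C; 4, Et2O, −78 → −25 °C; then 7, THF/HMPA, −78 °C → rt
Reagents that add atoms: none
Why: Deprotonated 8 (carbanion 9, stabilised by two sulfur atoms and silicon) opens epoxide 4 by SN2 attack at its unsubstituted CH2, which forms the C3–C4 bond; in Et2O the lithium alkoxide 10 is stable, and only when the polar THF/HMPA solution of 7 is added does the silyl group migrate from C3 to O5 (1,4-Brook rearrangement through a five-membered silicate made of Si, C3, C4, C5 and O5), regenerating a dithianyl carbanion (11) that is alkylated at C3 by the primary iodide 7 (C2–C3 bond). The closest known reaction type is the three-component silyl-dithiane linchpin coupling (Smith–Tietze coupling, type 1 anion relay chemistry), ended here by an alkyl iodide instead of a second epoxide, which is an ordinary alkylation of a 2-alkyl-2-lithio-1,3-dithiane. No ring is closed, since the 1,3-dithiane arrives intact and serves as the temporary ring that holds C3 at the ketone oxidation level. No new stereocentre arises: C3 carries two equal sulfur substituents, and C5 keeps the (R) configuration of 4 because its C–O bond is never broken. The step needs regioselective opening at the terminal epoxide carbon (secured by the bulk of the silylated carbanion), strict timing of the silyl shift (secured by the solvent switch, so that 11 forms only after 4 is consumed and meets only 7), and substitution over elimination at the 2-arylethyl iodide (favoured by the soft sulfur-stabilised carbanion and the low temperature).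

Step 6
Reactants: 12 tert-butyl{[(2R)-1-(2-{2-[4-(benzyloxy)-3-methoxyphenyl]ethyl}-1,3-dithian-2-yl)undecan-2-yl]oxy}dimethylsilane
Product: 13 (2R)-1-(2-{2-[4-(benzyloxy)-3-methoxyphenyl]ethyl}-1,3-dithian-2-yl)undecan-2-ol
Conditions: TBAF, THF, 0 °C → rt
Reagents that add atoms: none
Why: Fluoride-driven cleavage of the silyl ether (strong Si–F bond) is carried out while C3 is still a dithiane, so there is no carbonyl group and hence no risk of β-elimination of the C5 oxygen.

Step 7
Reactants: 13 (2R)-1-(2-{2-[4-(benzyloxy)-3-methoxyphenyl]ethyl}-1,3-dithian-2-yl)undecan-2-ol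
Product: 14 (5R)-1-[4-(benzyloxy)-3-methoxyphenyl]-5-hydroxytetradecan-3-one
Conditions: MeI (excess), CaCO3, MeCN/H2O (9:1), 40 °C
Reagents that add atoms: water, O
Why: In this alkylative dithiane hydrolysis S-methylation turns sulfur into a leaving group and water adds to the resulting thionium ion, which should unmask the C3 ketone under buffered, non-oxidising, metal-free conditions that spare the electron-rich arene, the benzyl ether and the aldol.

Step 8
Reactants: 14 (5R)-1-[4-(benzyloxy)-3-methoxyphenyl]-5-hydroxytetradecan-3-one
Product: 16 (3S,5R)-1-[4-(benzyloxy)-3-methoxyphenyl]tetradecane-3,5-diol, via diethylboron chelate 15 (not isolated)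
Conditions: Et2BOMe, THF/MeOH (4:1), −78 °C; NaBH4, −78 °C; then MeOH, repeated co-evaporation
Reagents that add atoms: none
Why: In this Narasaka–Prasad reduction Et2BOMe turns the C5 hydroxyl into a diethylborinate that chelates the C3 carbonyl in a six-membered half-chair with the nonyl group pseudo-equatorial, and NaBH4 then delivers hydride from outside along the axial trajectory, which should set C3 as (S), syn to the C5 oxygen.

Step 9
Reactants: 16 (3S,5R)-1-[4-(benzyloxy)-3-methoxyphenyl]tetradecane-3,5-diol
Product: 17 (3S,5R)-1-(4-hydroxy-3-methoxyphenyl)tetradecane-3,5-diol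
Conditions: H2 (1 atm), Pd/C, EtOAc, rt
Reagents that add atoms: none
Why: Hydrogenolysis of the benzyl aryl ether over palladium on carbon should free the phenol, while the two secondary alcohols, which are not benzylic, and both stereocentres are not affected.

**Compound list**

1 | (R)-epichlorohydrin, (2R)-2-(chloromethyl)oxirane | ClC[C@H]1CO1 | starting material
2 | octylmagnesium bromide | CCCCCCCC[Mg]Br | starting material
3 | (2R)-1-chloroundecan-2-ol | CCCCCCCCC[C@@H](O)CCl | intermediate
4 | (2R)-2-nonyloxirane | CCCCCCCCC[C@@H]1CO1 | intermediate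
5 | 4-(2-hydroxyethyl)-2-methoxyphenol (homovanillyl alcohol) | OCCc1ccc(O)c(OC)c1 | starting material
6 | 2-[4-(benzyloxy)-3-methoxyphenyl]ethan-1-ol | OCCc1ccc(OCc2ccccc2)c(OC)c1 | intermediate
7 | 1-(benzyloxy)-4-(2-iodoethyl)-2-methoxybenzene | ICCc1ccc(OCc2ccccc2)c(OC)c1 | intermediate
8 | 2-(tert-butyldimethylsilyl)-1,3-dithiane | CC(C)(C)[Si](C)(C)C1SCCCS1 | starting material
9 | 2-lithio-2-(tert-butyldimethylsilyl)-1,3-dithiane | [Li]C1([Si](C)(C)C(C)(C)C)SCCCS1 | intermediate
10 | lithium (2R)-1-[2-(tert-butyldimethylsilyl)-1,3-dithian-2-yl]undecan-2-olate | CCCCCCCCC[C@@H](O[Li])CC1([Si](C)(C)C(C)(C)C)SCCCS1 | intermediate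
11 | 2-lithio-2-[(2R)-2-(tert-butyldimethylsilyloxy)undecyl]-1,3-dithiane | CCCCCCCCC[C@@H](O[Si](C)(C)C(C)(C)C)CC1([Li])SCCCS1 | intermediate
12 | tert-butyl{[(2R)-1-(2-{2-[4-(benzyloxy)-3-methoxyphenyl]ethyl}-1,3-dithian-2-yl)undecan-2-yl]oxy}dimethylsilane | CCCCCCCCC[C@@H](O[Si](C)(C)C(C)(C)C)CC1(CCc2ccc(OCc3ccccc3)c(OC)c2)SCCCS1 | intermediate
13 | (2R)-1-(2-{2-[4-(benzyloxy)-3-methoxyphenyl]ethyl}-1,3-dithian-2-yl)undecan-2-ol | CCCCCCCCC[C@@H](O)CC1(CCc2ccc(OCc3ccccc3)c(OC)c2)SCCCS1 | intermediate
14 | (5R)-1-[4-(benzyloxy)-3-methoxyphenyl]-5-hydroxytetradecan-3-one | CCCCCCCCC[C@@H](O)CC(=O)CCc1ccc(OCc2ccccc2)c(OC)c1 | intermediate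
15 | (5R)-1-[4-(benzyloxy)-3-methoxyphenyl]-5-[(diethylboranyl)oxy]tetradecan-3-one (boron chelate) | CCCCCCCCC[C@@H](OB(CC)CC)CC(=O)CCc1ccc(OCc2ccccc2)c(OC)c1 | intermediate
16 | (3S,5R)-1-[4-(benzyloxy)-3-methoxyphenyl]tetradecane-3,5-diol | CCCCCCCCC[C@@H](O)C[C@@H](O)CCc1ccc(OCc2ccccc2)c(OC)c1 | intermediate
17 | (3S,5R)-1-(4-hydroxy-3-methoxyphenyl)tetradecane-3,5-diol | CCCCCCCCC[C@@H](O)C[C@@H](O)CCc1ccc(O)c(OC)c1 | target

**Totals**

Total step count: 9.
Longest linear sequence: 7 steps (steps 1, 2, 5, 6, 7, 8, 9).

**Steps most likely to fail**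

Step 5. The relayed tertiary dithianyllithium may act as a base on the 2-arylethyl iodide (elimination to the styrene) instead of as a nucleophile, or the silyl shift may stay incomplete so that part of the material is quenched before the second bond forms. The fallback drops the silyl relay and attaches the aryl arm first. It sets out from 7: parent 1,3-dithiane is lithiated (n-BuLi, THF, −30 °C) and alkylated with 7, where the unhindered secondary carbanion should favour substitution, to give 2-{2-[4-(benzyloxy)-3-methoxyphenyl]ethyl}-1,3-dithiane F1. F1 is lithiated again (n-BuLi, THF, −20 °C) and the anion opens epoxide 4 at its CH2, which forms the same C3–C4 bond and comes back to the route at 13, so that step 6 is no longer needed.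

Step 7. S-Alkylation of the hindered dialkyl dithiane may be slow, leaving the free aldol in a warm medium long enough for dehydration to the conjugated enone or retro-aldol cleavage. The fallback inverts the order of unmasking so that the aldol never meets these conditions as a free alcohol. It sets out from 12: the dithiane is hydrolysed first (MeI, CaCO3, MeCN/H2O, 40 °C) to (5R)-1-[4-(benzyloxy)-3-methoxyphenyl]-5-[(tert-butyldimethylsilyl)oxy]tetradecan-3-one F2, and the silyl ether is then cleaved with aqueous HF in MeCN at 0 °C, an acidic, non-basic fluoride source. This comes back to the route at 14.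

Step 8. If the boron chelate forms incompletely, hydride adds to the unchelated ketone and facial selectivity is lost, which would contaminate the product with the anti diol. The fallback moves the control to a lithium chelate of an ether. It sets out from 13: O-benzylation (NaH, BnBr, Bu4NI, THF/DMF, 0 °C → rt) should give 2-[(2R)-2-(benzyloxy)undecyl]-2-{2-[4-(benzyloxy)-3-methoxyphenyl]ethyl}-1,3-dithiane F3. Dithiane hydrolysis (MeI, CaCO3, MeCN/H2O) should give (5R)-5-(benzyloxy)-1-[4-(benzyloxy)-3-methoxyphenyl]tetradecan-3-one F4. Reduction with LiAlH4 and LiI in Et2O at −78 °C, the known syn-selective reduction of β-alkoxy ketones through a lithium chelate between the ether oxygen and the carbonyl, should give (3S,5R)-5-(benzyloxy)-1-[4-(benzyloxy)-3-methoxyphenyl]tetradecan-3-ol F5. Hydrogenolysis of both benzyl ethers (H2, Pd/C, EtOAc) comes back to the route at 17.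

**Further compounds**

F1 | step 5 | 2-{2-[4-(benzyloxy)-3-methoxyphenyl]ethyl}-1,3-dithiane | C1CSC(CCc2ccc(OCc3ccccc3)c(OC)c2)SC1
F2 | step 7 | (5R)-1-[4-(benzyloxy)-3-methoxyphenyl]-5-[(tert-butyldimethylsilyl)oxy]tetradecan-3-one | CCCCCCCCC[C@@H](O[Si](C)(C)C(C)(C)C)CC(=O)CCc1ccc(OCc2ccccc2)c(OC)c1
F3 | step 8 | 2-[(2R)-2-(benzyloxy)undecyl]-2-{2-[4-(benzyloxy)-3-methoxyphenyl]ethyl}-1,3-dithiane | CCCCCCCCC[C@@H](OCc1ccccc1)CC1(CCc2ccc(OCc3ccccc3)c(OC)c2)SCCCS1
F4 | step 8 | (5R)-5-(benzyloxy)-1-[4-(benzyloxy)-3-methoxyphenyl]tetradecan-3-one | CCCCCCCCC[C@@H](OCc1ccccc1)CC(=O)CCc1ccc(OCc2ccccc2)c(OC)c1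
F5 | step 8 | (3S,5R)-5-(benzyloxy)-1-[4-(benzyloxy)-3-methoxyphenyl]tetradecan-3-ol | CCCCCCCCC[C@@H](OCc1ccccc1)C[C@@H](O)CCc1ccc(OCc2ccccc2)c(OC)c1
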